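**Retrosynthetic overview**

1. The acrolein is made last, by allylic oxidation of a 2-isopropenyl group (SeO2, then MnO2). The C5 side-chain ester comes from asymmetric transfer hydrogenation of a 5-acetyl group and esterification with (R)-2-methylbutanoic acid.
2. Key disconnection O1–C2: the dihydrofuran ring is closed from a trans-(2R,3R)-2-aryl-3-isopropenyloxirane whose phenol oxygen O1 still carries the isovaleryl group. Zerovalent palladium opens the oxirane (a temporary ring), the C3 alkoxide takes the acyl group from O1, and the freed O1 closes on C2 with net retention, giving the 2,3-cis C3 ester in one operation.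
3. Enabling feature: C2 is allylic (bonded to the exocyclic C(=CH2) carbon) and vicinal to oxygenated C3, so its C–O bond can be ionised to a π-allyl. O1 on C7a is ortho to C3a, so O1 and the C3 oxygen are joined through O–C3–C3a–C7a–O1 and can pass an acyl group through a six-membered transition state, while O1 can reach C2 to close the five-membered ring.
4. The oxirane stereocentres come from Shi epoxidation of an (E)-styrenyl tertiary allylic alcohol, which is then dehydrated to the isopropenyl group. That alcohol is made by Heck coupling of O-isovaleryl 3-bromo-4-hydroxyacetophenone with 2-methylbut-3-en-2-ol.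
5. Ring order: benzene ring purchased; oxirane (temporary, step 3); dihydrofuran ring (step 5).

Key step: step 5

Remark: the D-fructose-derived Shi ketone is assumed to select the same alkene face on the (E)-styrenyl allylic alcohol as on trans-β-methylstyrene, and (R)-2-methylbutanoic acid is taken as a purchasable acid.

**Route**

Step 1
Reactants: 1 1-(3-bromo-4-hydroxyphenyl)ethan-1-one
Product: 2 4-acetyl-2-bromophenyl 3-methylbutanoate
Conditions: 3-methylbutanoyl chloride, Et3N, DMAP (cat.), CH2Cl2, 0 °C
Reagents that add atoms: 3-methylbutanoyl chloride, CC(C)CC(=O)Cl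
Why: O-acylation of the acidic phenol (Schotten–Baumann-type, DMAP acyl transfer) installs the ester that later serves as phenol protection and as the acyl donor for the C3 oxygen; no stereocenter is formed.

Step 2
Reactants: 2 4-acetyl-2-bromophenyl 3-methylbutanoate, 3 2-methylbut-3-en-2-ol
Product: 4 4-acetyl-2-[(1E)-3-hydroxy-3-methylbut-1-en-1-yl]phenyl 3-methylbutanoate
Conditions: Pd(OAc)2 (3 mol%), P(o-tol)3 (6 mol%), Et3N, MeCN, 85 °C
Reagents that add atoms: none
Why: Mizoroki–Heck reaction, in which the arylpalladium bromide adds to the terminal alkene carbon and syn β-hydride elimination can only give the (E)-alkene because the carbinol carbon bears no hydrogen; no stereocenter is formed.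

Step 3
Reactants: 4 4-acetyl-2-[(1E)-3-hydroxy-3-methylbut-1-en-1-yl]phenyl 3-methylbutanoate
Product: 5 4-acetyl-2-[(2R,3S)-3-(2-hydroxypropan-2-yl)oxiran-2-yl]phenyl 3-methylbutanoate
Conditions: Shi ketone (1,2:4,5-di-O-isopropylidene-β-D-erythro-2,3-hexodiulo-2,6-pyranose, 0.5 equiv), KHSO5 (as Oxone, 2KHSO5·KHSO4·K2SO4), K2CO3 (co-added, pH held at 8.5–9), Bu4NHSO4 (cat.), MeCN–CH2(OMe)2 / aq. Na2EDTA, 0 °C
Reagents that add atoms: potassium peroxymonosulfate, [K+].[O-]S(=O)(=O)OO
Why: Shi asymmetric epoxidation, in which the chiral dioxirane transfers oxygen to the single, trans-disubstituted alkene through a spiro transition state and sets both oxirane stereocenters with the facial sense known for trans-β-substituted styrenes, the pH being kept below the usual value so that the activated aryl ester should survive.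

Step 4
Reactants: 5 4-acetyl-2-[(2R,3S)-3-(2-hydroxypropan-2-yl)oxiran-2-yl]phenyl 3-methylbutanoate
Product: 6 4-acetyl-2-[(2R,3R)-3-(prop-1-en-2-yl)oxiran-2-yl]phenyl 3-methylbutanoate
Conditions: Martin sulfurane Ph2S[OC(CF3)2Ph]2, CH2Cl2, 0 °C to rt
Reagents that add atoms: none
Why: dehydration of a tertiary alcohol with Martin sulfurane, where only a methyl hydrogen can be lost (the alternative would be a methyleneoxirane), so the isopropenyl group results and the oxirane stereocenters are untouched (the descriptor of the second carbon changes from S to R only through the CIP priorities).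

Step 5
Reactants: 6 4-acetyl-2-[(2R,3R)-3-(prop-1-en-2-yl)oxiran-2-yl]phenyl 3-methylbutanoate
Product: 9 (2R,3R)-5-acetyl-2-(prop-1-en-2-yl)-2,3-dihydro-1-benzofuran-3-yl 3-methylbutanoate, via allylpalladium alkoxide zwitterion 7 (not isolated), via allylpalladium phenoxide zwitterion 8 (not isolated)
Conditions: Pd(PPh3)4 (5 mol%), THF, −20 to 0 °C, quenched at full conversion
Reagents that add atoms: none
Why: Proposed new method: zerovalent palladium ionises the allylic C2–O bond of the oxirane anti to oxygen to give the zwitterionic 2-methylallylpalladium alkoxide 7; the C3 alkoxide attacks the isovalerate on O1 through a six-membered transition state (O–C3–C3a–C7a–O1–C=O), which moves the acyl group to the C3 oxygen and frees the O1 phenoxide 8 (downhill, since the p-acetylphenoxide is the better-stabilised anion and an aryl ester is an activated ester), and the phenoxide then attacks allyl terminus C2 anti to palladium, releasing zerovalent palladium. The closest known reaction types are the zerovalent-palladium-catalysed cyclisation of hydroxy vinyl epoxides, which runs with double inversion, and base-induced O-to-O acyl migration; new is their coupling, with the ester as internal acyl donor and masked nucleophile. The dihydrofuran ring (O1, C2, C3, C3a, C7a) closes in a 5-exo mode on the allyl terminus, the other two allyl carbons staying outside the ring. C3 keeps the configuration set in step 3 because its C–O bond is never broken, and C2 is controlled by the oxirane: two inversions equal retention, so the trans-oxirane should give the 2,3-cis product (2R,3R). The step needs ring closure at C2 rather than at the CH2 terminus (five- against seven-membered ring) and ring closure faster than face exchange of the allyl unit or proton loss from 7; the intramolecular acyl shift onto an activated ester and the five-ring closure should secure this, and a weakly coordinating halide-free medium, low temperature and a stop at full conversion should keep the product allyl aryl ether from re-ionising.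

Step 6
Reactants: 9 (2R,3R)-5-acetyl-2-(prop-1-en-2-yl)-2,3-dihydro-1-benzofuran-3-yl 3-methylbutanoate
Product: 10 (2R,3R)-5-[(1R)-1-hydroxyethyl]-2-(prop-1-en-2-yl)-2,3-dihydro-1-benzofuran-3-yl 3-methylbutanoate
Conditions: RuCl[(R,R)-TsDPEN](p-cymene) (1 mol%), HCO2H–Et3N (5:2), CH2Cl2, rt
Reagents that add atoms: none
Why: Noyori asymmetric transfer hydrogenation, in which the (R,R)-TsDPEN ruthenium hydride delivers hydride to one face of the aryl methyl ketone through its six-membered outer-sphere transition state and gives the (R)-carbinol under catalyst control, leaving esters, alkene and ring stereocenters untouched.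

Step 7
Reactants: 10 (2R,3R)-5-[(1R)-1-hydroxyethyl]-2-(prop-1-en-2-yl)-2,3-dihydro-1-benzofuran-3-yl 3-methylbutanoate, 11 (2R)-2-methylbutanoic acid
Product: 12 (1R)-1-[(2R,3R)-3-(3-methylbutanoyloxy)-2-(prop-1-en-2-yl)-2,3-dihydro-1-benzofuran-5-yl]ethyl (2R)-2-methylbutanoate
Conditions: DIC, DMAP (cat.), CH2Cl2, 0 °C to rt
Reagents that add atoms: none
Why: Steglich esterification, in which the carbinol C–O bond is not broken, so its (R) configuration is retained and the α-stereocenter of the acid is carried over at low temperature.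

Step 8
Reactants: 12 (1R)-1-[(2R,3R)-3-(3-methylbutanoyloxy)-2-(prop-1-en-2-yl)-2,3-dihydro-1-benzofuran-5-yl]ethyl (2R)-2-methylbutanoate
Product: 13 (1R)-1-[(2R,3R)-2-(3-hydroxyprop-1-en-2-yl)-3-(3-methylbutanoyloxy)-2,3-dihydro-1-benzofuran-5-yl]ethyl (2R)-2-methylbutanoate
Conditions: SeO2 (0.5 equiv), t-BuOOH, CH2Cl2, rt
Reagents that add atoms: tert-butyl hydroperoxide, CC(C)(C)OO
Why: SeO2-catalysed allylic oxidation (Riley oxidation: ene reaction, then [2,3]-shift, with t-BuOOH as terminal oxidant), which on a 1,1-disubstituted alkene should oxidise the methyl group in preference to the methine, as known for isopropenyl groups on dihydrobenzofurans and terpenes; no stereocenter changes.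

Step 9
Reactants: 13 (1R)-1-[(2R,3R)-2-(3-hydroxyprop-1-en-2-yl)-3-(3-methylbutanoyloxy)-2,3-dihydro-1-benzofuran-5-yl]ethyl (2R)-2-methylbutanoate
Product: 14 (1R)-1-[(2R,3R)-3-(3-methylbutanoyloxy)-2-(3-oxoprop-1-en-2-yl)-2,3-dihydro-1-benzofuran-5-yl]ethyl (2R)-2-methylbutanoate
Conditions: MnO2 (activated, excess), CH2Cl2, rt
Reagents that add atoms: none
Why: MnO2 oxidation selective for the primary allylic alcohol, giving the 2-substituted acrolein under neutral conditions that should leave both esters and the C2 aryl ether alone; no stereocenter changes.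

**Compound list**

1 | 1-(3-bromo-4-hydroxyphenyl)ethan-1-one | CC(=O)c1ccc(O)c(Br)c1 | starting material
2 | 4-acetyl-2-bromophenyl 3-methylbutanoate | CC(=O)c1ccc(OC(=O)CC(C)C)c(Br)c1 | intermediate
3 | 2-methylbut-3-en-2-ol | C=CC(C)(C)O | starting material
4 | 4-acetyl-2-[(1E)-3-hydroxy-3-methylbut-1-en-1-yl]phenyl 3-methylbutanoate | CC(=O)c1ccc(OC(=O)CC(C)C)c(/C=C/C(C)(C)O)c1 | intermediate
5 | 4-acetyl-2-[(2R,3S)-3-(2-hydroxypropan-2-yl)oxiran-2-yl]phenyl 3-methylbutanoate | CC(=O)c1ccc(OC(=O)CC(C)C)c([C@H]2O[C@@H]2C(C)(C)O)c1 | intermediate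
6 | 4-acetyl-2-[(2R,3R)-3-(prop-1-en-2-yl)oxiran-2-yl]phenyl 3-methylbutanoate | CC(=O)c1ccc(OC(=O)CC(C)C)c([C@H]2O[C@@H]2C(C)=C)c1 | intermediate
7 | allylpalladium alkoxide zwitterion: bis(triphenylphosphine)palladium 2-methylallyl cation carrying the C3 alkoxide, aryl isovalerate intact (not isolated; drawn as its η1 form; C3 is S by CIP, same spatial arrangement as in 6) | CC(=O)c1ccc(OC(=O)CC(C)C)c(c1)[C@@H]([O-])/C=C(/C[Pd-]([P+](c2ccccc2)(c2ccccc2)c2ccccc2)[P+](c2ccccc2)(c2ccccc2)c2ccccc2)C | intermediate
8 | allylpalladium phenoxide zwitterion: the same allylpalladium cation after the O-to-O acyl shift, isovalerate on the C3 oxygen, O1 as phenoxide (not isolated; drawn as its η1 form) | CC(=O)c1ccc([O-])c(c1)[C@@H](OC(=O)CC(C)C)/C=C(/C[Pd-]([P+](c2ccccc2)(c2ccccc2)c2ccccc2)[P+](c2ccccc2)(c2ccccc2)c2ccccc2)C | intermediate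
9 | (2R,3R)-5-acetyl-2-(prop-1-en-2-yl)-2,3-dihydro-1-benzofuran-3-yl 3-methylbutanoate | C=C(C)[C@H]1Oc2ccc(C(C)=O)cc2[C@H]1OC(=O)CC(C)C | intermediate
10 | (2R,3R)-5-[(1R)-1-hydroxyethyl]-2-(prop-1-en-2-yl)-2,3-dihydro-1-benzofuran-3-yl 3-methylbutanoate | C=C(C)[C@H]1Oc2ccc([C@@H](C)O)cc2[C@H]1OC(=O)CC(C)C | intermediate
11 | (2R)-2-methylbutanoic acid | CC[C@@H](C)C(=O)O | starting material
12 | (1R)-1-[(2R,3R)-3-(3-methylbutanoyloxy)-2-(prop-1-en-2-yl)-2,3-dihydro-1-benzofuran-5-yl]ethyl (2R)-2-methylbutanoate | C=C(C)[C@H]1Oc2ccc([C@@H](C)OC(=O)[C@H](C)CC)cc2[C@H]1OC(=O)CC(C)C | intermediate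
13 | (1R)-1-[(2R,3R)-2-(3-hydroxyprop-1-en-2-yl)-3-(3-methylbutanoyloxy)-2,3-dihydro-1-benzofuran-5-yl]ethyl (2R)-2-methylbutanoate | C=C(CO)[C@H]1Oc2ccc([C@@H](C)OC(=O)[C@H](C)CC)cc2[C@H]1OC(=O)CC(C)C | intermediate
14 | (1R)-1-[(2R,3R)-3-(3-methylbutanoyloxy)-2-(3-oxoprop-1-en-2-yl)-2,3-dihydro-1-benzofuran-5-yl]ethyl (2R)-2-methylbutanoate (CNP0154159.2) | C=C(C=O)[C@H]1Oc2ccc([C@@H](C)OC(=O)[C@H](C)CC)cc2[C@H]1OC(=O)CC(C)C | target

**Step count and risks**

Total steps: 9. Longest linear sequence: 9 steps (from 1 to 14; acid 11 enters in step 7).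

Steps most likely to fail:

Step 5 (proposed new method). The acyl shift inside zwitterion 7 may be outrun by proton loss, which would isomerise the opened oxirane to a dienyl or carbonyl compound. The allyl unit may also change face before ring closure, or after it through re-ionisation of the allyl aryl ether, which would drain cis into trans material. Fallback with known chemistry, from 6 back to 9: the relay is given up. The aryl ester of 6 is cleaved with n-butylamine in THF at 0 °C to the free phenol 1-{4-hydroxy-3-[(2R,3R)-3-(prop-1-en-2-yl)oxiran-2-yl]phenyl}ethan-1-one F1. F1 is not stored but cyclised at once with Pd(PPh3)4, the established zerovalent-palladium cyclisation of hydroxy vinyl epoxides with net retention, to 1-[(2R,3R)-3-hydroxy-2-(prop-1-en-2-yl)-2,3-dihydro-1-benzofuran-5-yl]ethan-1-one F2. F2 is acylated with 3-methylbutanoyl chloride and pyridine to give 9.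

Step 3. The activated aryl ester may be hydrolysed at the pH the dioxirane cycle prefers, and oxygen transfer to an electron-poor, ortho-substituted styrene may be slow enough for catalyst decay to compete. Fallback from 1 back to 5: the phenol is carried as a base-stable silyl ether. Compound 1 is silylated (i-Pr3SiCl, imidazole) to 1-{3-bromo-4-[(triisopropylsilyl)oxy]phenyl}ethan-1-one F3. Heck coupling with 3 gives 1-{3-[(1E)-3-hydroxy-3-methylbut-1-en-1-yl]-4-[(triisopropylsilyl)oxy]phenyl}ethan-1-one F4. Shi epoxidation at the standard pH 10.5 gives 1-{3-[(2R,3S)-3-(2-hydroxypropan-2-yl)oxiran-2-yl]-4-[(triisopropylsilyl)oxy]phenyl}ethan-1-one F5. Bu4NF in the presence of 3-methylbutanoic anhydride then exchanges silyl for isovaleryl, the phenoxide being acylated as it forms, to give 5.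

Step 8. The ene reaction may take place at the C2–H bond instead of the methyl group (leading to ring cleavage), or the oxidation may stall or run past the alcohol unevenly. Fallback from 12 to 14: ene-type chlorination of the isopropenyl group (NaOCl, CeCl3·7H2O, CH2Cl2–H2O, 0 °C) gives the allylic chloride (1R)-1-[(2R,3R)-2-(3-chloroprop-1-en-2-yl)-3-(3-methylbutanoyloxy)-2,3-dihydro-1-benzofuran-5-yl]ethyl (2R)-2-methylbutanoate F6. Oxidation of the chloride with N-methylmorpholine N-oxide in MeCN (Ganem-type oxidation) gives 14 directly, without passing through 13.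

**Further compounds**

F1 | step 5 | 1-{4-hydroxy-3-[(2R,3R)-3-(prop-1-en-2-yl)oxiran-2-yl]phenyl}ethan-1-one | CC(=O)c1ccc(O)c([C@H]2O[C@@H]2C(C)=C)c1
F2 | step 5 | 1-[(2R,3R)-3-hydroxy-2-(prop-1-en-2-yl)-2,3-dihydro-1-benzofuran-5-yl]ethan-1-one | C=C(C)[C@H]1Oc2ccc(C(C)=O)cc2[C@H]1O
F3 | step 3 | 1-{3-bromo-4-[(triisopropylsilyl)oxy]phenyl}ethan-1-one | CC(=O)c1ccc(O[Si](C(C)C)(C(C)C)C(C)C)c(Br)c1
F4 | step 3 | 1-{3-[(1E)-3-hydroxy-3-methylbut-1-en-1-yl]-4-[(triisopropylsilyl)oxy]phenyl}ethan-1-one | CC(=O)c1ccc(O[Si](C(C)C)(C(C)C)C(C)C)c(/C=C/C(C)(C)O)c1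
F5 | step 3 | 1-{3-[(2R,3S)-3-(2-hydroxypropan-2-yl)oxiran-2-yl]-4-[(triisopropylsilyl)oxy]phenyl}ethan-1-one | CC(=O)c1ccc(O[Si](C(C)C)(C(C)C)C(C)C)c([C@H]2O[C@@H]2C(C)(C)O)c1
F6 | step 8 | (1R)-1-[(2R,3R)-2-(3-chloroprop-1-en-2-yl)-3-(3-methylbutanoyloxy)-2,3-dihydro-1-benzofuran-5-yl]ethyl (2R)-2-methylbutanoate | C=C(CCl)[C@H]1Oc2ccc([C@@H](C)OC(=O)[C@H](C)CC)cc2[C@H]1OC(=O)CC(C)C
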